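**Retrosynthetic overview**

1. Ring numbering: O1–C2(=O)–C3(Me)=C4–C5=C6–C7–C8–C9(Me)–C10(CH2-oxazolyl)–O11–C12(=O)–C13=C14–C15=C16–C17–C18–C19(Me)–C20(CH2-oxazolyl)–O1. The 20-membered ring is closed last, at C9–C10, by a nickel-catalysed stereoconvergent decarboxylative alkyl–alkyl coupling of an open chain that carries a secondary alkylzinc at C9 and an N-acyloxyphthalimide on C10; C9 and C10 are stereo-undefined before this step and both are set in it.
2. Enabling feature: C10 is a carbinol carbon bearing the ester oxygen O11 of the C12 dienoate. This α-acyloxy group stabilises a radical at C10, and its C12 carbonyl can chelate nickel (five-membered Ni–C10–O11–C12=O ring); the oxazole ring, insulated by one CH2, stays a spectator.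
3. The open chain is assembled from acid A (C2–C9), acid B (C12–C20 with its oxazole) and lactate C (C10, its CH2-oxazole and a sacrificial carboxyl) by two Mitsunobu esterifications, so no (Z,Z)-dienoyl carbon is ever activated; the second one inverts C20 and turns the anti crotylation product into the syn pair.
4. Only C19/C20 come from asymmetric catalysis (iridium-catalysed anti-crotylation of an oxazolylethanol); both (Z,Z)-dienoic acids come from Wittig reactions with 5-hydroxybutenolides.
5. Ring order: both oxazole rings are bought as 2-silyl-protected oxazole and never opened; the macrocycle is formed in the last step.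

Key step: step 22

Assumption: compounds 4, 8, 11, 16 and 23 are taken as purchasable, and C9 and C10 are deliberately carried as epimer mixtures because both centres are erased and reset in step 22.

**Route**

Step 1
Reactants: 1 2-methyltetrahydrofuran (racemic)
Product: 2 tert-butyl[(5-iodopentan-2-yl)oxy]dimethylsilane (racemic)
Conditions: TBSCl, NaI, MeCN, 55 °C
Reagents that add atoms: tert-butyldimethylsilyl chloride CC(C)(C)[Si](C)(C)Cl; sodium iodide [Na+].[I-]
Why: Ether cleavage by a halosilane: the silyl iodide formed in situ silylates the ring oxygen and iodide opens the oxonium ion by SN2 attack at the unhindered primary carbon, leaving the silyl group on the secondary oxygen; the stereocentre (C9 of the target) needs no control.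

Step 2
Reactants: 2 tert-butyl[(5-iodopentan-2-yl)oxy]dimethylsilane
Product: 3 {4-[(tert-butyldimethylsilyl)oxy]pentyl}triphenylphosphonium iodide
Conditions: PPh3, MeCN, 80 °C
Reagents that add atoms: triphenylphosphine c1ccc(cc1)P(c1ccccc1)c1ccccc1
Why: SN2 quaternisation of the phosphine by the primary iodide gives the Wittig salt, and the secondary silyl ether is inert.

Step 3
Reactants: 3 {4-[(tert-butyldimethylsilyl)oxy]pentyl}triphenylphosphonium iodide; 4 5-hydroxy-3-methylfuran-2(5H)-one
Product: 7 (2Z,4Z)-8-[(tert-butyldimethylsilyl)oxy]-2-methylnona-2,4-dienoic acid (acid A; racemic at C8), via phosphonium ylide 5 (not isolated), via sodium (2Z)-2-methyl-4-oxobut-2-enoate 6 (not isolated)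
Conditions: NaN(SiMe3)2 (2.05 equiv), THF, −78 °C; then 4, −78 to 0 °C; AcOH quench
Reagents that add atoms: none
Why: Salt-free Wittig olefination of the non-stabilised ylide with the ring-opened formylacrylate (formed from the hydroxybutenolide by the second equivalent of base) should give the new C5=C6 bond Z under kinetic control, while the C3=C4 bond keeps the Z geometry that was fixed in the butenolide ring, and the free acid results directly.

Step 4
Reactants: 8 2-(triisopropylsilyl)oxazole
Product: 10 [2-(triisopropylsilyl)oxazol-5-yl]magnesium bromide (titrated THF stock solution kept at −20 °C under argon and divided between steps 5 and 7), via 5-lithio-2-(triisopropylsilyl)oxazole 9 (not isolated)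
Conditions: n-BuLi, THF, −78 °C; MgBr2·OEt2, −78 to −20 °C
Reagents that add atoms: magnesium bromide (used as its diethyl etherate) Br[Mg]Br
Why: Directed C5 lithiation of the C2-silylated oxazole (the only acidic ring position left) followed by lithium-to-magnesium transmetalation gives the oxazolyl Grignard reagent; with C2 blocked the metalated ring cannot open to an isocyanoenolate, so one cold stock solution should serve both later steps.

Step 5
Reactants: 10 [2-(triisopropylsilyl)oxazol-5-yl]magnesium bromide (first portion of the stock solution); 11 methyl oxirane-2-carboxylate (racemic)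
Product: 12 methyl 2-hydroxy-3-[2-(triisopropylsilyl)oxazol-5-yl]propanoate (racemic)
Conditions: CuBr·SMe2 (10 mol%), THF, −40 to −20 °C; H2O
Reagents that add atoms: none
Why: Copper-catalysed SN2 opening of the glycidic ester at its unsubstituted carbon by the Grignard reagent (epoxide alkylation) gives the α-hydroxy ester, the low temperature sparing the ester carbonyl; the carbinol centre is left racemic on purpose because it becomes a planar radical in step 22.

Step 6
Reactants: 12 methyl 2-hydroxy-3-[2-(triisopropylsilyl)oxazol-5-yl]propanoate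
Product: 13 allyl 2-hydroxy-3-[2-(triisopropylsilyl)oxazol-5-yl]propanoate (lactate C; racemic)
Conditions: allyl alcohol (solvent), Ti(OiPr)4 (10 mol%), 80 °C
Reagents that add atoms: allyl alcohol C=CCO
Why: Titanate-catalysed transesterification exchanges methyl for allyl, an ester that can later be removed under neutral conditions in the presence of three other esters.

Step 7
Reactants: 10 [2-(triisopropylsilyl)oxazol-5-yl]magnesium bromide (second portion of the stock solution); 14 ethylene oxide
Product: 15 2-[2-(triisopropylsilyl)oxazol-5-yl]ethan-1-ol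
Conditions: CuBr·SMe2 (10 mol%), THF, −40 to 0 °C; H2O
Reagents that add atoms: none
Why: Copper-catalysed SN2 opening of ethylene oxide by the C5 oxazolyl Grignard reagent (epoxide alkylation) installs the hydroxyethyl arm, and no stereocentre is formed.

Step 8
Reactants: 15 2-[2-(triisopropylsilyl)oxazol-5-yl]ethan-1-ol; 16 but-3-en-2-yl acetate (racemic)
Product: 17 (2S,3R)-3-methyl-1-[2-(triisopropylsilyl)oxazol-5-yl]pent-4-en-2-ol
Conditions: [Ir(cod)Cl]2 (2.5 mol%), SEGPHOS (5 mol%; the enantiomer that gives 2S,3R), 4-cyano-3-nitrobenzoic acid (10 mol%), Cs2CO3 (20 mol%), THF, 90 °C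
Reagents that add atoms: none
Why: Iridium-catalysed transfer-hydrogenative carbonyl crotylation from the alcohol oxidation level: the alcohol is dehydrogenated to a transient aldehyde that is trapped by the (E)-σ-crotyliridium species through a chair transition state, which sets the anti relationship, while the chiral bisphosphine sets the absolute configuration of both new centres.

Step 9
Reactants: 17 (2S,3R)-3-methyl-1-[2-(triisopropylsilyl)oxazol-5-yl]pent-4-en-2-ol
Product: 18 5-{(2S,3R)-2-[(tert-butyldimethylsilyl)oxy]-3-methylpent-4-en-1-yl}-2-(triisopropylsilyl)oxazole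
Conditions: TBSOTf, 2,6-lutidine, CH2Cl2, −78 to 0 °C
Reagents that add atoms: tert-butyldimethylsilyl trifluoromethanesulfonate CC(C)(C)[Si](C)(C)OS(=O)(=O)C(F)(F)F
Why: Silylation of the hindered secondary alcohol with the silyl triflate (protecting-group installation) masks it for the following steps without touching the stereocentres.

Step 10
Reactants: 18 5-{(2S,3R)-2-[(tert-butyldimethylsilyl)oxy]-3-methylpent-4-en-1-yl}-2-(triisopropylsilyl)oxazole
Product: 19 (4R,5S)-5-[(tert-butyldimethylsilyl)oxy]-4-methyl-6-[2-(triisopropylsilyl)oxazol-5-yl]hexanal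
Conditions: Rh(acac)(CO)2 (1 mol%), Xantphos (2 mol%), CO/H2 (1:1, 10 bar), toluene, 70 °C
Reagents that add atoms: carbon monoxide [C-]#[O+]
Why: Rhodium-catalysed hydroformylation with the wide-bite-angle ligand places the formyl group on the terminal carbon of the α-branched vinyl group (linear selectivity) and leaves the stereocentres untouched.

Step 11
Reactants: 19 (4R,5S)-5-[(tert-butyldimethylsilyl)oxy]-4-methyl-6-[2-(triisopropylsilyl)oxazol-5-yl]hexanal
Product: 20 (4R,5S)-5-[(tert-butyldimethylsilyl)oxy]-4-methyl-6-[2-(triisopropylsilyl)oxazol-5-yl]hexan-1-ol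
Conditions: NaBH4, MeOH, 0 °C
Reagents that add atoms: none
Why: Borohydride reduction of the aldehyde gives the primary alcohol (carbonyl reduction) and no stereocentre is touched.

Step 12
Reactants: 20 (4R,5S)-5-[(tert-butyldimethylsilyl)oxy]-4-methyl-6-[2-(triisopropylsilyl)oxazol-5-yl]hexan-1-ol
Product: 21 5-{(2S,3R)-2-[(tert-butyldimethylsilyl)oxy]-6-iodo-3-methylhexyl}-2-(triisopropylsilyl)oxazole
Conditions: PPh3, imidazole, I2, CH2Cl2, 0 °C
Reagents that add atoms: iodine [I][I]
Why: Appel iodination converts the primary alcohol into the iodide by SN2 displacement of its alkoxyphosphonium ion under buffered conditions that spare both silyl groups.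

Step 13
Reactants: 21 5-{(2S,3R)-2-[(tert-butyldimethylsilyl)oxy]-6-iodo-3-methylhexyl}-2-(triisopropylsilyl)oxazole
Product: 22 {(4R,5S)-5-[(tert-butyldimethylsilyl)oxy]-4-methyl-6-[2-(triisopropylsilyl)oxazol-5-yl]hexyl}triphenylphosphonium iodide
Conditions: PPh3, MeCN, 80 °C
Reagents that add atoms: triphenylphosphine c1ccc(cc1)P(c1ccccc1)c1ccccc1
Why: SN2 quaternisation of the phosphine by the primary iodide gives the Wittig salt, and the bulky C2 silyl group shields the oxazole nitrogen from competing alkylation.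

Step 14
Reactants: 22 {(4R,5S)-5-[(tert-butyldimethylsilyl)oxy]-4-methyl-6-[2-(triisopropylsilyl)oxazol-5-yl]hexyl}triphenylphosphonium iodide; 23 5-hydroxyfuran-2(5H)-one
Product: 26 (2Z,4Z,8R,9S)-9-[(tert-butyldimethylsilyl)oxy]-8-methyl-10-[2-(triisopropylsilyl)oxazol-5-yl]deca-2,4-dienoic acid (acid B), via phosphonium ylide 24 (not isolated), via sodium (2Z)-4-oxobut-2-enoate 25 (not isolated)
Conditions: NaN(SiMe3)2 (2.05 equiv), THF, −78 °C; then 23, −78 to 0 °C; AcOH quench
Reagents that add atoms: none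
Why: Salt-free Wittig olefination of the non-stabilised ylide with the ring-opened formylacrylate should give the new C4=C5 bond Z while the C2=C3 bond keeps the Z geometry of the butenolide, and the C2 silyl group blocks the only acidic oxazole C–H so that neither base nor ylide can metalate the ring.

Step 15
Reactants: 26 acid B; 13 lactate C
Product: 27 allyl 2-{[(2Z,4Z,8R,9S)-9-[(tert-butyldimethylsilyl)oxy]-8-methyl-10-[2-(triisopropylsilyl)oxazol-5-yl]deca-2,4-dienoyl]oxy}-3-[2-(triisopropylsilyl)oxazol-5-yl]propanoate (both epimers at the propanoate C2)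
Conditions: PPh3, DIAD, THF, 0 °C to rt
Reagents that add atoms: none
Why: Mitsunobu esterification: the carboxylate of acid B displaces the activated α-hydroxy ester oxygen by SN2, so the (2Z,4Z)-dienoyl carbon is never activated and cannot isomerise; the inverted centre (C10 of the target) is racemic and is reset in step 22.

Step 16
Reactants: 27 silylated diester
Product: 28 allyl 2-{[(2Z,4Z,8R,9S)-9-hydroxy-8-methyl-10-(oxazol-5-yl)deca-2,4-dienoyl]oxy}-3-(oxazol-5-yl)propanoate (both epimers at the propanoate C2)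
Conditions: HF·pyridine, pyridine, THF, 0 °C to rt
Reagents that add atoms: none
Why: Fluoride-mediated desilylation cleaves the O–Si bond of the secondary silyl ether and protodesilylates both oxazole C2–Si bonds in one operation, while the allyl ester and the dienoate ester are inert to buffered HF·pyridine.

Step 17
Reactants: 28 hydroxy diester; 7 acid A
Product: 29 allyl 2-{[(2Z,4Z,8R,9R)-9-{[(2Z,4Z)-8-[(tert-butyldimethylsilyl)oxy]-2-methylnona-2,4-dienoyl]oxy}-8-methyl-10-(oxazol-5-yl)deca-2,4-dienoyl]oxy}-3-(oxazol-5-yl)propanoate (epimer mixture at the silyloxy carbon and at the propanoate C2)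
Conditions: PPh3, DIAD, toluene, 0 °C to rt
Reagents that add atoms: none
Why: Mitsunobu esterification: the carbinol (C20 of the target) is activated as its alkoxyphosphonium ion and displaced by the carboxylate of acid A in an SN2 step, which inverts it from S to R (the syn C19/C20 pair) and never activates the (2Z,4Z)-dienoyl carbon.

Step 18
Reactants: 29 silyl ether triester
Product: 30 allyl 2-{[(2Z,4Z,8R,9R)-9-{[(2Z,4Z)-8-hydroxy-2-methylnona-2,4-dienoyl]oxy}-8-methyl-10-(oxazol-5-yl)deca-2,4-dienoyl]oxy}-3-(oxazol-5-yl)propanoate (epimer mixture)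
Conditions: HF·pyridine, pyridine, THF, 0 °C
Reagents that add atoms: none
Why: Fluoride-mediated cleavage of the remaining secondary silyl ether frees the alcohol at the future C9 without touching the esters or dienes.

Step 19
Reactants: 30 hydroxy triester
Product: 31 allyl 2-{[(2Z,4Z,8R,9R)-9-{[(2Z,4Z)-8-iodo-2-methylnona-2,4-dienoyl]oxy}-8-methyl-10-(oxazol-5-yl)deca-2,4-dienoyl]oxy}-3-(oxazol-5-yl)propanoate (epimer mixture)
Conditions: PPh3, imidazole, I2 (premixed), CH2Cl2, 0 °C, dark
Reagents that add atoms: iodine [I][I]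
Why: Appel iodination converts the secondary alcohol into the iodide by SN2 displacement of its alkoxyphosphonium ion; premixing iodine with the phosphine avoids free iodine that could isomerise the dienes, and the configuration at this carbon is irrelevant because it is erased in step 22.

Step 20
Reactants: 31 iodo triester
Product: 32 2-{[(2Z,4Z,8R,9R)-9-{[(2Z,4Z)-8-iodo-2-methylnona-2,4-dienoyl]oxy}-8-methyl-10-(oxazol-5-yl)deca-2,4-dienoyl]oxy}-3-(oxazol-5-yl)propanoic acid (epimer mixture)
Conditions: Pd(PPh3)4 (5 mol%), N-methylaniline, THF, rt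
Reagents that add atoms: none
Why: Tsuji–Trost deallylation: zerovalent palladium ionises only the allyl ester and N-methylaniline traps the allyl fragment, which frees the carboxyl group under neutral conditions without touching the other esters, the dienes or the unactivated secondary iodide.

Step 21
Reactants: 32 iodo acid
Product: 33 1,3-dioxoisoindolin-2-yl 2-{[(2Z,4Z,8R,9R)-9-{[(2Z,4Z)-8-iodo-2-methylnona-2,4-dienoyl]oxy}-8-methyl-10-(oxazol-5-yl)deca-2,4-dienoyl]oxy}-3-(oxazol-5-yl)propanoate (epimer mixture)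
Conditions: N-hydroxyphthalimide, DIC, DMAP (10 mol%), CH2Cl2, 0 °C to rt
Reagents that add atoms: N-hydroxyphthalimide O=C1c2ccccc2C(=O)N1O
Why: Carbodiimide (Steglich-type) esterification of the α-acyloxy acid with N-hydroxyphthalimide gives the redox-active ester, and the only acyl carbon activated is the saturated one, so the dienoates cannot isomerise.

Step 22
Reactants: 33 redox-active ester with secondary iodide
Product: 35 (3Z,5Z,9R,10R,13Z,15Z,19R,20R)-3,9,19-trimethyl-10,20-bis(oxazol-5-ylmethyl)-1,11-dioxacycloicosa-3,5,13,15-tetraene-2,12-dione (target), via secondary alkylzinc iodide 34 (not isolated)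
Conditions: Zn dust (activated with TMSCl and 1,2-dibromoethane), LiCl, THF, 30 °C; decant from zinc; syringe-pump addition to NiBr2(dme) (20 mol%), iPr-pybox [2,6-bis(4-isopropyl-4,5-dihydrooxazol-2-yl)pyridine, 24 mol%; the enantiomer that gives 10R], THF/DMA, 0 °C, final 2 mM; H2O
Reagents that add atoms: none
Why: Proposed new method: zinc inserts only into the C9–I bond (the N-acyloxyphthalimide is not reduced by zinc in the absence of nickel) and the secondary alkyl group is passed to nickel; the resulting monovalent alkylnickel transfers one electron to the redox-active ester, which loses phthalimidate and CO2, and the α-acyloxy radical at C10 is captured by nickel so that reductive elimination from trivalent nickel forms C9–C10. The closest known reaction types are the nickel-catalysed decarboxylative alkyl–alkyl Negishi coupling of N-acyloxyphthalimides with alkylzinc reagents and the enantioconvergent nickel couplings of α-acyloxy and α-amido alkyl electrophiles, including doubly stereoconvergent couplings that set vicinal centres; new are the ring-closing use, the unactivated secondary zinc partner and the combination of both stereoconvergences. The 20-membered ring closes end to end by intramolecular cross-coupling at nickel (no small cyclic transition state; slow addition keeps the open-chain zinc species near 2 mM). C10 is controlled by the chiral pybox ligand: its radical is planar, so both C10 epimers of 33 converge, and the C12 carbonyl on O11 chelates nickel in a five-membered ring (Ni–C10–O11–C12=O) that fixes the face to which C9 is delivered. C9 is controlled in the same reductive elimination: the secondary alkyl–nickel bond is configurationally labile, so both C9 epimers funnel through the diastereomeric transition state favoured by the ligand pocket and the ring-forming tether, which should be the one leading to the syn 9R,10R pair, and this is the less secure of the two centres. The step needs chemoselectivity over two (Z,Z)-dienoates and two oxazoles, which should be secured because the coupling cycle itself generates no radical at C9 (so no 6-exo attack on C4 during the nickel step), alkylzinc halides do not add to dienoates, the C10 radical has only a disfavoured 5-endo path to C14, and (Z,Z)-dienes cannot adopt the s-cis geometry needed to bind nickel.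

**Compound list**

1 | 2-methyltetrahydrofuran (racemic) | CC1CCCO1 | starting material
2 | tert-butyl[(5-iodopentan-2-yl)oxy]dimethylsilane (racemic) | CC(CCCI)O[Si](C)(C)C(C)(C)C | intermediate
3 | {4-[(tert-butyldimethylsilyl)oxy]pentyl}triphenylphosphonium iodide | CC(CCC[P+](c1ccccc1)(c1ccccc1)c1ccccc1)O[Si](C)(C)C(C)(C)C.[I-] | intermediate
4 | 5-hydroxy-3-methylfuran-2(5H)-one | CC1=CC(O)OC1=O | starting material
5 | {4-[(tert-butyldimethylsilyl)oxy]pentylidene}triphenylphosphorane | CC(CCC=P(c1ccccc1)(c1ccccc1)c1ccccc1)O[Si](C)(C)C(C)(C)C | intermediate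
6 | sodium (2Z)-2-methyl-4-oxobut-2-enoate | C/C(=C/C=O)C(=O)[O-].[Na+] | intermediate
7 | (2Z,4Z)-8-[(tert-butyldimethylsilyl)oxy]-2-methylnona-2,4-dienoic acid (acid A; racemic at C8) | C/C(=C/C=C\CCC(C)O[Si](C)(C)C(C)(C)C)C(=O)O | intermediate
8 | 2-(triisopropylsilyl)oxazole | CC(C)[Si](C(C)C)(C(C)C)c1ncco1 | starting material
9 | 5-lithio-2-(triisopropylsilyl)oxazole | [Li]c1cnc([Si](C(C)C)(C(C)C)C(C)C)o1 | intermediate
10 | [2-(triisopropylsilyl)oxazol-5-yl]magnesium bromide (THF stock solution) | Br[Mg]c1cnc([Si](C(C)C)(C(C)C)C(C)C)o1 | intermediate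
11 | methyl oxirane-2-carboxylate (racemic) | COC(=O)C1CO1 | starting material
12 | methyl 2-hydroxy-3-[2-(triisopropylsilyl)oxazol-5-yl]propanoate (racemic) | COC(=O)C(O)Cc1cnc([Si](C(C)C)(C(C)C)C(C)C)o1 | intermediate
13 | allyl 2-hydroxy-3-[2-(triisopropylsilyl)oxazol-5-yl]propanoate (lactate C; racemic) | C=CCOC(=O)C(O)Cc1cnc([Si](C(C)C)(C(C)C)C(C)C)o1 | intermediate
14 | ethylene oxide | C1CO1 | starting material
15 | 2-[2-(triisopropylsilyl)oxazol-5-yl]ethan-1-ol | OCCc1cnc([Si](C(C)C)(C(C)C)C(C)C)o1 | intermediate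
16 | but-3-en-2-yl acetate (racemic) | CC(OC(C)=O)C=C | starting material
17 | (2S,3R)-3-methyl-1-[2-(triisopropylsilyl)oxazol-5-yl]pent-4-en-2-ol | C=C[C@@H](C)[C@H](Cc1cnc([Si](C(C)C)(C(C)C)C(C)C)o1)O | intermediate
18 | 5-{(2S,3R)-2-[(tert-butyldimethylsilyl)oxy]-3-methylpent-4-en-1-yl}-2-(triisopropylsilyl)oxazole | C=C[C@@H](C)[C@H](Cc1cnc([Si](C(C)C)(C(C)C)C(C)C)o1)O[Si](C)(C)C(C)(C)C | intermediate
19 | (4R,5S)-5-[(tert-butyldimethylsilyl)oxy]-4-methyl-6-[2-(triisopropylsilyl)oxazol-5-yl]hexanal | O=CCC[C@@H](C)[C@H](Cc1cnc([Si](C(C)C)(C(C)C)C(C)C)o1)O[Si](C)(C)C(C)(C)C | intermediate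
20 | (4R,5S)-5-[(tert-butyldimethylsilyl)oxy]-4-methyl-6-[2-(triisopropylsilyl)oxazol-5-yl]hexan-1-ol | OCCC[C@@H](C)[C@H](Cc1cnc([Si](C(C)C)(C(C)C)C(C)C)o1)O[Si](C)(C)C(C)(C)C | intermediate
21 | 5-{(2S,3R)-2-[(tert-butyldimethylsilyl)oxy]-6-iodo-3-methylhexyl}-2-(triisopropylsilyl)oxazole | ICCC[C@@H](C)[C@H](Cc1cnc([Si](C(C)C)(C(C)C)C(C)C)o1)O[Si](C)(C)C(C)(C)C | intermediate
22 | {(4R,5S)-5-[(tert-butyldimethylsilyl)oxy]-4-methyl-6-[2-(triisopropylsilyl)oxazol-5-yl]hexyl}triphenylphosphonium iodide | [I-].c1ccccc1[P+](c1ccccc1)(c1ccccc1)CCC[C@@H](C)[C@H](Cc1cnc([Si](C(C)C)(C(C)C)C(C)C)o1)O[Si](C)(C)C(C)(C)C | intermediate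
23 | 5-hydroxyfuran-2(5H)-one | O=C1C=CC(O)O1 | starting material
24 | {(4R,5S)-5-[(tert-butyldimethylsilyl)oxy]-4-methyl-6-[2-(triisopropylsilyl)oxazol-5-yl]hexylidene}triphenylphosphorane | c1ccccc1P(c1ccccc1)(c1ccccc1)=CCC[C@@H](C)[C@H](Cc1cnc([Si](C(C)C)(C(C)C)C(C)C)o1)O[Si](C)(C)C(C)(C)C | intermediate
25 | sodium (2Z)-4-oxobut-2-enoate | O=C/C=C\C(=O)[O-].[Na+] | intermediate
26 | (2Z,4Z,8R,9S)-9-[(tert-butyldimethylsilyl)oxy]-8-methyl-10-[2-(triisopropylsilyl)oxazol-5-yl]deca-2,4-dienoic acid (acid B) | OC(=O)/C=C\C=C/CC[C@@H](C)[C@H](Cc1cnc([Si](C(C)C)(C(C)C)C(C)C)o1)O[Si](C)(C)C(C)(C)C | intermediate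
27 | allyl 2-{[(2Z,4Z,8R,9S)-9-[(tert-butyldimethylsilyl)oxy]-8-methyl-10-[2-(triisopropylsilyl)oxazol-5-yl]deca-2,4-dienoyl]oxy}-3-[2-(triisopropylsilyl)oxazol-5-yl]propanoate (both epimers at the propanoate C2) | C=CCOC(=O)C(Cc1cnc([Si](C(C)C)(C(C)C)C(C)C)o1)OC(=O)/C=C\C=C/CC[C@@H](C)[C@H](Cc1cnc([Si](C(C)C)(C(C)C)C(C)C)o1)O[Si](C)(C)C(C)(C)C | intermediate
28 | allyl 2-{[(2Z,4Z,8R,9S)-9-hydroxy-8-methyl-10-(oxazol-5-yl)deca-2,4-dienoyl]oxy}-3-(oxazol-5-yl)propanoate (both epimers at the propanoate C2) | C=CCOC(=O)C(Cc1cnco1)OC(=O)/C=C\C=C/CC[C@@H](C)[C@H](Cc1cnco1)O | intermediate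
29 | allyl 2-{[(2Z,4Z,8R,9R)-9-{[(2Z,4Z)-8-[(tert-butyldimethylsilyl)oxy]-2-methylnona-2,4-dienoyl]oxy}-8-methyl-10-(oxazol-5-yl)deca-2,4-dienoyl]oxy}-3-(oxazol-5-yl)propanoate (epimer mixture) | C=CCOC(=O)C(Cc1cnco1)OC(=O)/C=C\C=C/CC[C@@H](C)[C@@H](Cc1cnco1)OC(=O)/C(C)=C\C=C/CCC(C)O[Si](C)(C)C(C)(C)C | intermediate
30 | allyl 2-{[(2Z,4Z,8R,9R)-9-{[(2Z,4Z)-8-hydroxy-2-methylnona-2,4-dienoyl]oxy}-8-methyl-10-(oxazol-5-yl)deca-2,4-dienoyl]oxy}-3-(oxazol-5-yl)propanoate (epimer mixture) | C=CCOC(=O)C(Cc1cnco1)OC(=O)/C=C\C=C/CC[C@@H](C)[C@@H](Cc1cnco1)OC(=O)/C(C)=C\C=C/CCC(C)O | intermediate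
31 | allyl 2-{[(2Z,4Z,8R,9R)-9-{[(2Z,4Z)-8-iodo-2-methylnona-2,4-dienoyl]oxy}-8-methyl-10-(oxazol-5-yl)deca-2,4-dienoyl]oxy}-3-(oxazol-5-yl)propanoate (epimer mixture) | C=CCOC(=O)C(Cc1cnco1)OC(=O)/C=C\C=C/CC[C@@H](C)[C@@H](Cc1cnco1)OC(=O)/C(C)=C\C=C/CCC(C)I | intermediate
32 | 2-{[(2Z,4Z,8R,9R)-9-{[(2Z,4Z)-8-iodo-2-methylnona-2,4-dienoyl]oxy}-8-methyl-10-(oxazol-5-yl)deca-2,4-dienoyl]oxy}-3-(oxazol-5-yl)propanoic acid (epimer mixture) | OC(=O)C(Cc1cnco1)OC(=O)/C=C\C=C/CC[C@@H](C)[C@@H](Cc1cnco1)OC(=O)/C(C)=C\C=C/CCC(C)I | intermediate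
33 | 1,3-dioxoisoindolin-2-yl 2-{[(2Z,4Z,8R,9R)-9-{[(2Z,4Z)-8-iodo-2-methylnona-2,4-dienoyl]oxy}-8-methyl-10-(oxazol-5-yl)deca-2,4-dienoyl]oxy}-3-(oxazol-5-yl)propanoate (epimer mixture) | O=C(ON1C(=O)c2ccccc2C1=O)C(Cc1cnco1)OC(=O)/C=C\C=C/CC[C@@H](C)[C@@H](Cc1cnco1)OC(=O)/C(C)=C\C=C/CCC(C)I | intermediate
34 | secondary alkylzinc iodide derived from 33 (iodozinc at the former C–I carbon) | O=C(ON1C(=O)c2ccccc2C1=O)C(Cc1cnco1)OC(=O)/C=C\C=C/CC[C@@H](C)[C@@H](Cc1cnco1)OC(=O)/C(C)=C\C=C/CCC(C)[Zn]I | intermediate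
35 | (3Z,5Z,9R,10R,13Z,15Z,19R,20R)-3,9,19-trimethyl-10,20-bis(oxazol-5-ylmethyl)-1,11-dioxacycloicosa-3,5,13,15-tetraene-2,12-dione | C/C1=C/C=C\CC[C@@H](C)[C@@H](Cc2cnco2)OC(=O)/C=C\C=C/CC[C@@H](C)[C@@H](Cc2cnco2)OC1=O | target

**Step count and risks**

Total step count: 22. Longest linear sequence: 17 steps (step 4, steps 7–14, then steps 15–22).

Steps most likely to fail:

Step 22 (proposed new method). What may go wrong: radical leakage during zinc insertion with 6-exo attack on C4; β-hydride elimination and chain walking of the secondary alkylnickel; insufficient facial discrimination at C9 in the reductive elimination; intermolecular coupling outrunning ring closure. Fallback: the ring is closed instead at O11–C12 by Mitsunobu macrolactonisation, using only known chemistry. The fallback sets out from phosphonium salt 22, hydroxybutenolide 4 and acid 26. Wittig reaction of the ylide from 22 with 4 (NaN(SiMe3)2, THF, −78 °C) gives (2Z,4Z,8R,9S)-9-[(tert-butyldimethylsilyl)oxy]-2,8-dimethyl-10-[2-(triisopropylsilyl)oxazol-5-yl]deca-2,4-dienoic acid F1. Acid 26 is alkylated with allyl bromide and K2CO3 in DMF to its allyl ester F2 and desilylated with HF·pyridine to allyl (2Z,4Z,8R,9S)-9-hydroxy-8-methyl-10-(oxazol-5-yl)deca-2,4-dienoate F3. Mitsunobu esterification of F3 with F1 (inversion at the carbinol) gives the silylated diester F4, HF·pyridine gives the hydroxy diester F5, and Pd(PPh3)4 with N-methylaniline gives the seco acid F6. Mitsunobu macrolactonisation of F6 (PPh3, DIAD, toluene, high dilution; inversion at C10) comes back to the route at target 35.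

Step 17. What may go wrong: elimination or stalled SN2 displacement at the hindered, β-branched alkoxyphosphonium ion. Fallback: from alcohol 28, Dess–Martin oxidation gives the ketone F7, Corey–Bakshi–Shibata reduction with catecholborane gives the syn (9R) alcohol F8, and Shiina esterification with acid 7 (2-methyl-6-nitrobenzoic anhydride, DMAP, Et3N; retention) comes back to the route at ester 29.

Step 14. What may go wrong: erosion of Z geometry through ylide equilibration or isomerisation of the formylacrylate, and base attack on the oxazole if the C2 silyl group is lost. Fallback: from aldehyde 19, Stork–Zhao olefination (iodomethyltriphenylphosphonium iodide, NaN(SiMe3)2, THF, −78 °C) gives the (Z)-vinyl iodide F9, and Stille coupling with (Z)-3-(tributylstannyl)acrylic acid (Pd2(dba)3, AsPh3, NMP, rt) comes back to the route at acid 26.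

Further compounds
F1 | step 22 | (2Z,4Z,8R,9S)-9-[(tert-butyldimethylsilyl)oxy]-2,8-dimethyl-10-[2-(triisopropylsilyl)oxazol-5-yl]deca-2,4-dienoic acid | C/C(=C/C=C\CC[C@@H](C)[C@H](Cc1cnc([Si](C(C)C)(C(C)C)C(C)C)o1)O[Si](C)(C)C(C)(C)C)C(=O)O
F2 | step 22 | allyl (2Z,4Z,8R,9S)-9-[(tert-butyldimethylsilyl)oxy]-8-methyl-10-[2-(triisopropylsilyl)oxazol-5-yl]deca-2,4-dienoate | C=CCOC(=O)/C=C\C=C/CC[C@@H](C)[C@H](Cc1cnc([Si](C(C)C)(C(C)C)C(C)C)o1)O[Si](C)(C)C(C)(C)C
F3 | step 22 | allyl (2Z,4Z,8R,9S)-9-hydroxy-8-methyl-10-(oxazol-5-yl)deca-2,4-dienoate | C=CCOC(=O)/C=C\C=C/CC[C@@H](C)[C@H](Cc1cnco1)O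
F4 | step 22 | allyl (2Z,4Z,8R,9R)-9-{[(2Z,4Z,8R,9S)-9-[(tert-butyldimethylsilyl)oxy]-2,8-dimethyl-10-[2-(triisopropylsilyl)oxazol-5-yl]deca-2,4-dienoyl]oxy}-8-methyl-10-(oxazol-5-yl)deca-2,4-dienoate | C=CCOC(=O)/C=C\C=C/CC[C@@H](C)[C@@H](Cc1cnco1)OC(=O)/C(C)=C\C=C/CC[C@@H](C)[C@H](Cc1cnc([Si](C(C)C)(C(C)C)C(C)C)o1)O[Si](C)(C)C(C)(C)C
F5 | step 22 | allyl (2Z,4Z,8R,9R)-9-{[(2Z,4Z,8R,9S)-9-hydroxy-2,8-dimethyl-10-(oxazol-5-yl)deca-2,4-dienoyl]oxy}-8-methyl-10-(oxazol-5-yl)deca-2,4-dienoate | C=CCOC(=O)/C=C\C=C/CC[C@@H](C)[C@@H](Cc1cnco1)OC(=O)/C(C)=C\C=C/CC[C@@H](C)[C@H](Cc1cnco1)O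
F6 | step 22 | (2Z,4Z,8R,9R)-9-{[(2Z,4Z,8R,9S)-9-hydroxy-2,8-dimethyl-10-(oxazol-5-yl)deca-2,4-dienoyl]oxy}-8-methyl-10-(oxazol-5-yl)deca-2,4-dienoic acid | OC(=O)/C=C\C=C/CC[C@@H](C)[C@@H](Cc1cnco1)OC(=O)/C(C)=C\C=C/CC[C@@H](C)[C@H](Cc1cnco1)O
F7 | step 17 | allyl 2-{[(2Z,4Z,8R)-8-methyl-10-(oxazol-5-yl)-9-oxodeca-2,4-dienoyl]oxy}-3-(oxazol-5-yl)propanoate | C=CCOC(=O)C(Cc1cnco1)OC(=O)/C=C\C=C/CC[C@@H](C)C(=O)Cc1cnco1
F8 | step 17 | allyl 2-{[(2Z,4Z,8R,9R)-9-hydroxy-8-methyl-10-(oxazol-5-yl)deca-2,4-dienoyl]oxy}-3-(oxazol-5-yl)propanoate | C=CCOC(=O)C(Cc1cnco1)OC(=O)/C=C\C=C/CC[C@@H](C)[C@@H](Cc1cnco1)O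
F9 | step 14 | 5-{(2S,3R,6Z)-2-[(tert-butyldimethylsilyl)oxy]-7-iodo-3-methylhept-6-en-1-yl}-2-(triisopropylsilyl)oxazole | I/C=C\CC[C@@H](C)[C@H](Cc1cnc([Si](C(C)C)(C(C)C)C(C)C)o1)O[Si](C)(C)C(C)(C)C
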